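**Retrosynthetic overview**
- The target is a diaryl ether. Ring A (3,5-dibromo-2-methoxyphenyl) comes from a catechol monoether by late OH-directed dibromination and O-methylation. The ring B hydroxyl at C6' comes from a boronate.
- The strategy rests on ring B: C2'(Br)-C3'(H)-C4'(Br)-C5'(Br) is the C5-C4-C3-C2 carbon chain of 2,3,5-tribromothiophene, and C1'(OAr)-C6'(OH) are the two carbons of an aryloxyalkyne carrying boron.
- Key disconnection: C1'-C2' and C5'-C6' by Diels-Alder addition of an ynol ether pinacolboronate across C2/C5 of 2,3,5-tribromothiophene 1,1-dioxide, then loss of SO2.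
- Ring order: ring A is bought as catechol; ring B is the only ring built (step 5). Then MOM removal, Br2, MeI, and C-B to C-OH.

Key step: step 5

Remark: the target has no stereocentre, so no configuration has to be set; the E geometry of vinyl ether 4 is destroyed in step 3 and is of no consequence.

**Step 1**
Reactants: 1 catechol
Product: 2 2-(methoxymethoxy)phenol
Conditions: NaH (1.0 equiv), MOMCl (1.0 equiv), THF-DMF, 0 °C → rt
Reagents that add atoms: chloromethyl methyl ether, COCCl
Why: Williamson O-alkylation (MOM protection) of the monosodium catecholate; with one equivalent each of base and MOMCl the monoether should predominate and is separated from catechol by aqueous wash and from the bis-ether by chromatography.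

**Step 2**
Reactants: 2 2-(methoxymethoxy)phenol; 3 trichloroethylene
Product: 4 1-{[(E)-1,2-dichloroethenyl]oxy}-2-(methoxymethoxy)benzene
Conditions: K2CO3, DMF, 70 °C
Reagents that add atoms: none
Why: Dichlorovinyl ether synthesis: K2CO3 turns trichloroethylene into dichloroacetylene in situ and the phenoxide adds anti across it, which should give the E-dichloroenol ether, while the MOM acetal is inert to base.

**Step 3**
Reactants: 4 1-{[(E)-1,2-dichloroethenyl]oxy}-2-(methoxymethoxy)benzene; 5 2-isopropoxy-4,4,5,5-tetramethyl-1,3,2-dioxaborolane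
Product: 9 2-{[2-(methoxymethoxy)phenoxy]ethynyl}-4,4,5,5-tetramethyl-1,3,2-dioxaborolane, via chloroalkyne 6 (not isolated), via lithium acetylide 7 (not isolated), via lithium alkynylborate 8 (not isolated)
Conditions: n-BuLi (2.05 equiv), Et2O, -78 → -40 °C; then 5, -78 °C; then HCl in Et2O (1.0 equiv), -78 °C → rt; filter LiCl, use promptly
Reagents that add atoms: none
Why: Ynol ether synthesis from a dichlorovinyl ether (dehydrochlorination to the chloroalkyne, then Li-Cl exchange) followed by the standard alkynylboronate synthesis (borate formation, then removal of isopropoxide with exactly one equivalent of anhydrous HCl); at -78 °C vinylic deprotonation should outrun ortho-lithiation next to OMOM, and an aryl ynol ether cannot fragment to a ketene by retro-ene loss.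

**Step 4**
Reactants: 10 2,3,5-tribromothiophene
Product: 11 2,3,5-tribromothiophene 1,1-dioxide
Conditions: (CF3CO)2O, urea·H2O2 (forms CF3CO3H), CH2Cl2, 0 °C → rt; store cold
Reagents that add atoms: trifluoroperacetic acid (made in situ), OOC(=O)C(F)(F)F
Why: S-oxidation of a halogen-deactivated thiophene with trifluoroperacetic acid, the oxidant class used for polyhalothiophene dioxides; three bromines should slow Diels-Alder self-dimerisation enough for the dioxide to be isolated.

**Step 5**
Reactants: 9 2-{[2-(methoxymethoxy)phenoxy]ethynyl}-4,4,5,5-tetramethyl-1,3,2-dioxaborolane; 11 2,3,5-tribromothiophene 1,1-dioxide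
Product: 13 2-{2,3,5-tribromo-6-[2-(methoxymethoxy)phenoxy]phenyl}-4,4,5,5-tetramethyl-1,3,2-dioxaborolane, via sulfone-bridged cycloadduct 12 (not isolated)
Conditions: 9 (1.2 equiv), PhMe, 80 → 110 °C, Ar sweep (-SO2)
Reagents that add atoms: none
Why: Proposed new method: the sulfone locks an electron-poor s-cis diene and the aryloxy group raises the alkyne HOMO, so an inverse-electron-demand, concerted but asynchronous (4+2) cycloaddition across thiophene C2 and C5 should give the 7-thiabicyclo[2.2.1]heptadiene 7,7-dioxide 12, which loses SO2 cheletropically and aromatises to 13 without a change of oxidation level. The closest known reactions are Diels-Alder/SO2-extrusion benzannulations of halogenated thiophene 1,1-dioxides with alkynes and cycloadditions of alkynyl pinacolboronates that give arylboronates; an ynol ether boronate has not been used as the dienophile. Six-membered ring B is closed by the intermolecular cycloaddition itself, which forms C1'-C2' and C5'-C6' together, and the two bridgehead stereocentres of 12 vanish on aromatisation, so nothing stereochemical has to be controlled. The step needs regioselectivity: the boron-bearing alkyne carbon, which is beta to oxygen and carries the larger HOMO coefficient, must bond to thiophene C2 (the terminus next to C3-Br) and the oxygen-bearing carbon to C5 (next to C4-H). Bromine at C3 is on balance electron-withdrawing, so it should enlarge the diene LUMO coefficient at the adjacent terminus C2 and stabilise the negative charge building on C3 and on the alpha-sulfonyl carbon C5, which favours this orientation, though probably only moderately. Both orientations put the boronate next to a bromine, so sterics discriminate little, and the regiochemistry should be confirmed by HMBC/NOE from H3' before going on.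

**Step 6**
Reactants: 13 2-{2,3,5-tribromo-6-[2-(methoxymethoxy)phenoxy]phenyl}-4,4,5,5-tetramethyl-1,3,2-dioxaborolane
Product: 14 2-[3,4,6-tribromo-2-(4,4,5,5-tetramethyl-1,3,2-dioxaborolan-2-yl)phenoxy]phenol
Conditions: conc. HCl (cat.), MeOH-THF, 40 °C
Reagents that add atoms: none
Why: Acid-catalysed acetal exchange (MOM cleavage) with methanol, under which aryl bromides, the diaryl ether and the hindered pinacol boronate should not react.

**Step 7**
Reactants: 14 2-[3,4,6-tribromo-2-(4,4,5,5-tetramethyl-1,3,2-dioxaborolan-2-yl)phenoxy]phenol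
Product: 15 2,4-dibromo-6-[3,4,6-tribromo-2-(4,4,5,5-tetramethyl-1,3,2-dioxaborolan-2-yl)phenoxy]phenol
Conditions: Br2 (2.05 equiv), CH2Cl2, -20 → 0 °C
Reagents that add atoms: bromine, BrBr
Why: Electrophilic aromatic bromination directed by the free phenol of ring A to its para and remaining ortho positions; ring B carries three bromines and boron in place of OH, so C3' and the C-B bond should stay untouched at low temperature with two equivalents of Br2.

**Step 8**
Reactants: 15 2,4-dibromo-6-[3,4,6-tribromo-2-(4,4,5,5-tetramethyl-1,3,2-dioxaborolan-2-yl)phenoxy]phenol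
Product: 16 2-[2,3,5-tribromo-6-(3,5-dibromo-2-methoxyphenoxy)phenyl]-4,4,5,5-tetramethyl-1,3,2-dioxaborolane
Conditions: MeI, K2CO3, dry DMF, rt
Reagents that add atoms: iodomethane, CI
Why: Williamson O-methylation of the acidic dibromophenol under anhydrous conditions, which the pinacol boronate tolerates.

**Step 9**
Reactants: 16 2-[2,3,5-tribromo-6-(3,5-dibromo-2-methoxyphenoxy)phenyl]-4,4,5,5-tetramethyl-1,3,2-dioxaborolane
Product: 17 2,3,5-tribromo-6-(3,5-dibromo-2-methoxyphenoxy)phenol (target)
Conditions: 30% aq. H2O2, NaHCO3, THF-H2O, 0 °C → rt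
Reagents that add atoms: hydrogen peroxide, OO
Why: Oxidation of the arylboronate by hydroperoxide (1,2-aryl shift from boron to oxygen at the same carbon), run near neutral pH because a di-ortho-substituted electron-poor arylboronate is prone to base-mediated protodeboronation.

**Compound list**
1 | catechol (benzene-1,2-diol) | Oc1ccccc1O | starting material
2 | 2-(methoxymethoxy)phenol | COCOc1ccccc1O | intermediate
3 | trichloroethylene | ClC=C(Cl)Cl | starting material
4 | 1-{[(E)-1,2-dichloroethenyl]oxy}-2-(methoxymethoxy)benzene | COCOc1ccccc1O/C(Cl)=C\Cl | intermediate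
5 | 2-isopropoxy-4,4,5,5-tetramethyl-1,3,2-dioxaborolane | CC(C)OB1OC(C)(C)C(C)(C)O1 | starting material
6 | 1-[(chloroethynyl)oxy]-2-(methoxymethoxy)benzene | COCOc1ccccc1OC#CCl | intermediate (not isolated)
7 | lithium [2-(methoxymethoxy)phenoxy]ethynide | COCOc1ccccc1OC#C[Li] | intermediate (not isolated)
8 | lithium isopropoxy{[2-(methoxymethoxy)phenoxy]ethynyl}(pinacolato)borate | [Li+].COCOc1ccccc1OC#C[B-]1(OC(C)C)OC(C)(C)C(C)(C)O1 | intermediate (not isolated)
9 | 2-{[2-(methoxymethoxy)phenoxy]ethynyl}-4,4,5,5-tetramethyl-1,3,2-dioxaborolane | COCOc1ccccc1OC#CB1OC(C)(C)C(C)(C)O1 | intermediate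
10 | 2,3,5-tribromothiophene | Brc1cc(Br)c(Br)s1 | starting material
11 | 2,3,5-tribromothiophene 1,1-dioxide | O=S1(=O)C(Br)=CC(Br)=C1Br | intermediate
12 | 1,4,5-tribromo-2-[2-(methoxymethoxy)phenoxy]-3-(4,4,5,5-tetramethyl-1,3,2-dioxaborolan-2-yl)-7-thiabicyclo[2.2.1]hepta-2,5-diene 7,7-dioxide (racemic, transient) | O=S1(=O)C2(Br)C(Br)=CC1(Br)C(Oc3ccccc3OCOC)=C2B4OC(C)(C)C(C)(C)O4 | intermediate (not isolated)
13 | 2-{2,3,5-tribromo-6-[2-(methoxymethoxy)phenoxy]phenyl}-4,4,5,5-tetramethyl-1,3,2-dioxaborolane | COCOc1ccccc1Oc1c(Br)cc(Br)c(Br)c1B1OC(C)(C)C(C)(C)O1 | intermediate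
14 | 2-[3,4,6-tribromo-2-(4,4,5,5-tetramethyl-1,3,2-dioxaborolan-2-yl)phenoxy]phenol | Oc1ccccc1Oc1c(Br)cc(Br)c(Br)c1B1OC(C)(C)C(C)(C)O1 | intermediate
15 | 2,4-dibromo-6-[3,4,6-tribromo-2-(4,4,5,5-tetramethyl-1,3,2-dioxaborolan-2-yl)phenoxy]phenol | Oc1c(Br)cc(Br)cc1Oc1c(Br)cc(Br)c(Br)c1B1OC(C)(C)C(C)(C)O1 | intermediate
16 | 2-[2,3,5-tribromo-6-(3,5-dibromo-2-methoxyphenoxy)phenyl]-4,4,5,5-tetramethyl-1,3,2-dioxaborolane | COc1c(Br)cc(Br)cc1Oc1c(Br)cc(Br)c(Br)c1B1OC(C)(C)C(C)(C)O1 | intermediate
17 | 2,3,5-tribromo-6-(3,5-dibromo-2-methoxyphenoxy)phenol | COc1c(Br)cc(Br)cc1Oc1c(Br)cc(Br)c(Br)c1O | target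

**Step count**
Total: 9 steps. Longest linear sequence: 8 steps (1, 2, 3, 5, 6, 7, 8, 9); step 4 is the convergent branch.

**Steps most likely to fail**

1. Step 5. The alkyne may add in the opposite orientation (boron ending next to the bromine that neighbours C-H). The push-pull alkyne may instead add stepwise across C4=C5 in a (2+2) sense. The dioxide may also decompose or dimerise before cycloaddition.
Fallback (known chemistry; sets out from 2 and comes back at 17): the diaryl ether is made by SNAr and the ring B hydroxyl by Baeyer-Villiger oxidation.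
   - 1,4-Dibromo-2-fluorobenzene is lithiated between F and Br with LiN(iPr)2 (THF, -78 °C) and formylated with DMF to 3,6-dibromo-2-fluorobenzaldehyde F1.
   - NBS in conc. H2SO4 brominates para to fluorine and meta to the formyl group, giving 2,3,5-tribromo-6-fluorobenzaldehyde F2.
   - The potassium salt of 2 (K2CO3, DMF, 60 °C) displaces the fluoride ortho to CHO, giving 2,3,5-tribromo-6-[2-(methoxymethoxy)phenoxy]benzaldehyde F3.
   - HCl/MeOH removes MOM to give 2,3,5-tribromo-6-(2-hydroxyphenoxy)benzaldehyde F4.
   - Br2 (2 equiv, CH2Cl2, 0 °C) brominates ring A ortho and para to its OH, giving 2,3,5-tribromo-6-(3,5-dibromo-2-hydroxyphenoxy)benzaldehyde F5; ring B is deactivated by CHO and three bromines.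
   - MeI/K2CO3 gives 2,3,5-tribromo-6-(3,5-dibromo-2-methoxyphenoxy)benzaldehyde F6.
   - Baeyer-Villiger oxidation with mCPBA (CH2Cl2, NaHCO3) gives 2,3,5-tribromo-6-(3,5-dibromo-2-methoxyphenoxy)phenyl formate F7, which K2CO3/MeOH cleaves to 17.

2. Step 3. The acid quench may protonate the C-B bond, add HCl to the ynol ether or remove MOM, and the boronate may hydrolyse during isolation.
Fallback (sets out from 4, comes back at 9): acetylide 7 is generated from 4 as before and trapped with ClB(N(iPr)2)2 instead of 5. No acid is needed, and the product is N,N,N',N'-tetraisopropyl-1-{[2-(methoxymethoxy)phenoxy]ethynyl}boranediamine F8, isolated by filtration from LiCl and distillation or crystallisation. Exchange with pinacol (PhMe, 60 °C, iPr2NH removed under vacuum) then gives 9 under neutral conditions.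

3. Step 4. Oxidation of the electron-poor sulfur may stall at the S-oxide, which dimerises, or the dioxide may self-dimerise by Diels-Alder reaction during isolation.
Fallback (sets out from 10, comes back at 11): oxidise a silylated, more electron-rich thiophene and restore the bromines afterwards.
   - Two successive alpha-selective Br-Li exchanges on 10 (n-BuLi, THF, -78 °C), each quenched with Me3SiCl, give 3-bromo-2,5-bis(trimethylsilyl)thiophene F9.
   - mCPBA (CH2Cl2, rt) oxidises it to 3-bromo-2,5-bis(trimethylsilyl)thiophene 1,1-dioxide F10.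
   - Ipso-bromodesilylation of both C-Si bonds with Br2/AgBF4 (CH2Cl2, 0 °C) gives 11.

**Further compounds**
F1 | step 5 | 3,6-dibromo-2-fluorobenzaldehyde | O=Cc1c(F)c(Br)ccc1Br
F2 | step 5 | 2,3,5-tribromo-6-fluorobenzaldehyde | O=Cc1c(F)c(Br)cc(Br)c1Br
F3 | step 5 | 2,3,5-tribromo-6-[2-(methoxymethoxy)phenoxy]benzaldehyde | O=Cc1c(Oc2ccccc2OCOC)c(Br)cc(Br)c1Br
F4 | step 5 | 2,3,5-tribromo-6-(2-hydroxyphenoxy)benzaldehyde | O=Cc1c(Oc2ccccc2O)c(Br)cc(Br)c1Br
F5 | step 5 | 2,3,5-tribromo-6-(3,5-dibromo-2-hydroxyphenoxy)benzaldehyde | O=Cc1c(Oc2cc(Br)cc(Br)c2O)c(Br)cc(Br)c1Br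
F6 | step 5 | 2,3,5-tribromo-6-(3,5-dibromo-2-methoxyphenoxy)benzaldehyde | O=Cc1c(Oc2cc(Br)cc(Br)c2OC)c(Br)cc(Br)c1Br
F7 | step 5 | 2,3,5-tribromo-6-(3,5-dibromo-2-methoxyphenoxy)phenyl formate | O=COc1c(Oc2cc(Br)cc(Br)c2OC)c(Br)cc(Br)c1Br
F8 | step 3 | N,N,N',N'-tetraisopropyl-1-{[2-(methoxymethoxy)phenoxy]ethynyl}boranediamine | COCOc1ccccc1OC#CB(N(C(C)C)C(C)C)N(C(C)C)C(C)C
F9 | step 4 | 3-bromo-2,5-bis(trimethylsilyl)thiophene | C[Si](C)(C)c1cc(Br)c([Si](C)(C)C)s1
F10 | step 4 | 3-bromo-2,5-bis(trimethylsilyl)thiophene 1,1-dioxide | C[Si](C)(C)C1=CC(Br)=C([Si](C)(C)C)S1(=O)=O
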